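## The problem

Shanciguol has no stereocentre and no fused ring. Four benzene rings are held together only by two CH2 links and one CH2CH2 link, so the whole difficulty lies in the substitution pattern of the central ring A. Ring A is a pentasubstituted resorcinol: C1 carries the 2-(3-hydroxyphenyl)ethyl chain, C2 and C6 the two 4-hydroxybenzyl groups, C3 and C5 the hydroxyls, and only C4 keeps a hydrogen. Three carbon substituents are contiguous, and each benzyl group is wedged between the chain and an oxygen. With no stereocentre there is nothing for one centre to relay to another; the task is purely regiochemical, and the mirror plane through C1 and C4 need not be used in the assembly. Five free phenols make the compound oxidation-prone under base. The bonds from ring A to the 4-hydroxybenzyl carbons can ionise under strong acid, because both partners stabilise a benzylic cation. The phenols are therefore carried as ethers or an ester and released last, in the cold. The enabling feature is that C4–C5–C6–C1 of ring A (oxygen on C5, benzyl on C6, chain on C1) are the diene carbons C3–C4–C5–C6 of a 4-oxygenated 5,6-disubstituted 2-pyrone, while C2–C3 with its benzyl group and oxygen are the two carbons of a 1-alkoxyalkyne. The nucleophilic alkyne carbon and the electrophilic pyrone C6 are polarity-matched, so ring A can be built by cycloaddition instead of by substitution of an existing benzene.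

## Retrosynthesis

**Unmasking (17 ⇒ 16 ⇒ 15).** Only O–C bonds are cut. The target 17 is traced to the phenol 16, which carries one ethyl and three methyl ethers, and 16 to the pivalate 15. Methyl ethers on the outer rings survive every earlier reagent. The ethyl ether and the pivalate are not chosen as protecting groups; they are what the two cycloaddition partners leave behind. The forward reactions are a mild methanolysis and one Lewis-acid dealkylation, placed last so that the free polyphenol is never exposed to base or oxidants.

**Ring A (15 ⇒ 9 + 13, through 14).** The bonds C1–C2 and C3–C4 of ring A are cut. This leads back to the pyrone pivalate 9, which carries the chain, one benzyl group and one oxygen, and to the ynol ether 13, which carries the other benzyl group and the second oxygen. The bicyclic lactone 14 is the unisolated link between them. The neighbouring cuts at the benzyl–ring bonds would fall back on substituting a resorcinol, where C2/C6 must be distinguished from C4 and from the outer anisole rings. Here every substituent sits where its fragment places it, and the only open question is one regiochemical sense of a polar (4+2) addition. Both precursors are acyclic or monocyclic and about half the size of 15. The forward step needs a 4-oxygenated, 5,6-dialkylated pyrone to act as an electron-poor diene. Two choices support this. The oxygen at C4 is carried as a pivalate rather than an ether, which lowers the LUMO. The reaction is driven by pressure rather than heat, because ethyl ynol ethers fragment to ketene and ethylene at temperatures a thermal variant would need.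

**Pyrone (9 ⇒ 8 ⇒ 5 + 6, through 7).** Removing the acyl group gives the 4-hydroxypyrone 8. Cutting its C4–C5 and O1–C2 bonds (pyrone numbering) gives the enol silane 5 and malonyl dichloride 6, with the keto acid chloride 7 as the unisolated intermediate. This three-carbon-plus-three-atom annulation is preferred to a linear triketo ester build-up because it makes the ring in one operation from a regiodefined enol derivative. It requires that the enol double bond of 5 lie on the 4-methoxybenzyl side of the carbonyl.

**Enol silane (5 ⇒ 4 ⇒ 1 + 2, through 3).** The saturated ketone corresponding to 5 has two nearly identical CH2CH2Ar arms and cannot be enolised selectively. The enol silane is therefore derived from the enone 4 by 1,4-addition of Si–H, which places the double bond unambiguously. Enone 4 is cut at its C=C bond to 4-(3-methoxyphenyl)butan-2-one 1 and 4-methoxybenzaldehyde 2, with the aldol 3 as intermediate. The forward reaction needs condensation at the methyl group of 1, the normal course under base.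

**Ynol ether (13 ⇒ 10 + 11, through 12).** The C(sp)–CH2 bond is cut, giving ethoxyacetylene 10 and 4-methoxybenzyl bromide 11, joined through lithium ethoxyacetylide 12. Both are catalogue compounds, and the forward step is a single SN2 alkylation.

## Roads not taken

**Alternative 1:** Ring A is cut at C1–C2 and C1–C6. The dianion of the diketone A1 would be acylated at a terminal α-carbon by the cinnamic N-methoxy-N-methylamide A2. The resulting triketone A3 would close by intramolecular aldol condensation to the stilbene resorcinol A4, which then needs alkene hydrogenation and demethylation.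
- Merits: the route follows the biosynthetic logic of stilbenoids, uses the symmetry of the target, fixes the oxygen pattern automatically, and would reach the target in about five steps, clearly fewer than the chosen plan.
- Weak points: A2 offers the dianion both a 1,2- and a 1,4-site. The terminal carbon of A1 is secondary and hindered. In A3 the carbonyl that must accept the aldol is cross-conjugated and flanked by a substituted carbon, and the attacking carbon is again secondary. A3 also has competing O-cyclisations, to a pyranone and by oxa-Michael addition to the styryl enone.
- Comparison: both plans rest on an untested ring-forming step, and Alternative 1 wins on step count. The chosen plan offers a cycloaddition made irreversible by CO2 loss, with no lower-energy heterocyclisation available to its partners, and stable, separately preparable fragments that allow a failure to be located.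

**Alternative 2:** The two aryl–CH bonds to the outer 4-oxygenated rings are cut. An excess of the Grignard reagent A6 would add to both formyl groups of the dialdehyde A5 to give the bis(diarylcarbinol) A7. Ionic deoxygenation with a silane and acid, then demethylation, would follow.
- Merits: every step is a known reaction type, the two-directional addition uses the symmetry, and the diastereomer mixture of A7 does not matter. In certainty per step this road is better than the chosen one, and its length (about seven steps) is comparable.
- Weak points: A5 requires two formylations of ring A at the positions flanking the chain. The second is on a ring deactivated by the first formyl group and at a site crowded by the chain, with the position between the two methoxy groups competing. Oxygen is added at two carbons only to be removed again. The deoxygenation passes through doubly benzylic cations held next to the tethered 3-methoxyphenyl ring, which can close a seven-membered ring by Friedel–Crafts attack before hydride arrives.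
- Comparison: the chosen plan fixes the pattern by construction, needs no electrophilic substitution of ring A, and generates no benzylic cation before the last step. It pays for this with a key step that has no precedent.

**Alternative 3:** Ring A is cut at C1–C2 and C4–C5. With a strong alkoxide base the ketone A8 would add through its methylene α-carbon to the β-carbon of the enoate A9, and its methyl group would then attack the ester to close the cyclohexane-1,3-dione A10. Dehydrogenation to the resorcinol and demethylation would follow.
- Merits: cheap materials, base-only chemistry, and a reaction class long used for 5-alkylresorcinols. The route is about as long as the chosen one and contains no unprecedented reaction type.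
- Weak points: A8 must react first through its more substituted α-carbon and then through its methyl group; the reverse order gives an isomeric dione. A9 is an α,β-disubstituted enoate and a poor, reversible Michael acceptor. A10 must then be oxidised to the aromatic level in the presence of four benzylic CH2 groups and three electron-rich arenes.
- Comparison: the chosen plan has no regiochemical ambiguity of this kind, since the enol position is set through the enone, and it arrives at the aromatic oxidation level without an oxidant. Alternative 3 has the advantage of simpler equipment and no high-pressure step.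

Key step: step 6

## Route

Remark: 1 is taken as a catalogue compound; 5 is expected mainly as the (Z)-isomer and its geometry is lost in step 3; 3, 7 and 14 are racemic and never isolated.

Step 1
Reactants: 1 4-(3-methoxyphenyl)butan-2-one; 2 4-methoxybenzaldehyde
Product: 4 (E)-1-(4-methoxyphenyl)-5-(3-methoxyphenyl)pent-1-en-3-one, via aldol adduct 3 (not isolated)
Conditions: NaOH (aq., cat.), EtOH, 0 °C to rt
Reagents that add atoms: none
Why: Claisen–Schmidt condensation; under base a methyl ketone condenses through its methyl group because the aldol at the methylene is reversible and dehydrates poorly, and E1cB loss of water from 3 should give the anisyl-conjugated (E)-enone.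

Step 2
Reactants: 4 (E)-1-(4-methoxyphenyl)-5-(3-methoxyphenyl)pent-1-en-3-one
Product: 5 triethyl{[(2Z)-1-(4-methoxyphenyl)-5-(3-methoxyphenyl)pent-2-en-3-yl]oxy}silane
Conditions: Et3SiH, RhCl(PPh3)3 (cat.), THF, 50 °C
Reagents that add atoms: triethylsilane, CC[SiH](CC)CC
Why: Rhodium-catalysed 1,4-hydrosilylation of an enone with a monohydrosilane delivers hydride to the β-carbon and silicon to oxygen, so the enol double bond should be fixed on the 4-methoxybenzyl side, which enolisation of the saturated ketone could not achieve.

Step 3
Reactants: 5 triethyl{[(2Z)-1-(4-methoxyphenyl)-5-(3-methoxyphenyl)pent-2-en-3-yl]oxy}silane; 6 malonyl dichloride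
Product: 8 4-hydroxy-5-(4-methoxybenzyl)-6-[2-(3-methoxyphenyl)ethyl]-2H-pyran-2-one, via keto acid chloride 7 (not isolated)
Conditions: Et2O, −78 °C to rt
Reagents that add atoms: none
Why: Acylative annulation of a silyl enol ether with malonyl dichloride; the enol carbon is C-acylated with loss of the silyl chloride, the enol oxygen of 7 then closes on the second acid chloride (6-exo-trig lactonisation) and tautomerisation should give the 4-hydroxy-2-pyrone with the benzyl group at C5 and the chain at C6.

Step 4
Reactants: 8 4-hydroxy-5-(4-methoxybenzyl)-6-[2-(3-methoxyphenyl)ethyl]-2H-pyran-2-one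
Product: 9 5-(4-methoxybenzyl)-6-[2-(3-methoxyphenyl)ethyl]-2-oxo-2H-pyran-4-yl pivalate
Conditions: PivCl, Et3N, CH2Cl2, 0 °C
Reagents that add atoms: pivaloyl chloride, CC(C)(C)C(=O)Cl
Why: O-acylation of the acidic 4-hydroxyl of a vinylogous acid; the hindered acyl chloride and the absence of a nucleophilic catalyst should prevent O-to-C3 acyl migration.

Step 5
Reactants: 10 ethoxyacetylene; 11 4-methoxybenzyl bromide
Product: 13 1-ethoxy-3-(4-methoxyphenyl)prop-1-yne, via lithium ethoxyacetylide 12 (not isolated)
Conditions: n-BuLi, THF, −78 °C; then 11, DMPU, −78 °C to rt
Reagents that add atoms: none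
Why: SN2 alkylation of a lithium alkoxyacetylide by a reactive benzylic bromide in a dipolar cosolvent; 13 should be isolated on base-washed support because ynol ethers hydrate under acid.

Step 6
Reactants: 9 5-(4-methoxybenzyl)-6-[2-(3-methoxyphenyl)ethyl]-2-oxo-2H-pyran-4-yl pivalate; 13 1-ethoxy-3-(4-methoxyphenyl)prop-1-yne
Product: 15 5-ethoxy-2,4-bis(4-methoxybenzyl)-3-[2-(3-methoxyphenyl)ethyl]phenyl pivalate, via bicyclic lactone 14 (not isolated)
Conditions: 13 (3 equiv), CH2Cl2, 10 kbar, 50 °C; then 1 bar, PhMe, 80 °C
Reagents that add atoms: none
Why: Proposed new method: the pyrone 9 (LUMO largest at C6) and the ynol ether 13 (HOMO largest at the benzyl-bearing carbon) should combine in an asynchronous inverse-demand (4+2) cycloaddition in which the bond to C6 leads and the ethoxy-bearing carbon then closes on C3, the diene terminus made nucleophilic by the oxygen at C4. Ring A is closed in this single intermolecular cycloaddition as the 2-oxabicyclo[2.2.2]octadienone 14, which loses CO2 by retro-(4+2) and becomes aromatic; the two bridgehead stereocentres of 14 vanish in that step, so no stereocentre has to be controlled. The closest known reaction type is the Diels–Alder reaction of 2-pyrones with alkynes followed by CO2 extrusion, in which ynamines and ketene acetals join their nucleophilic carbon to pyrone C6; a 4-acyloxy-5,6-dialkylpyrone paired with an ynol ether has not been shown. The selectivity needed is regiochemical and rests on the match between the nucleophilic alkyne carbon and the vinylogous acyl carbon C6, which places the ethoxy carbon next to the unsubstituted C3 and gives the 1,3-dioxygenated ring. Pressure replaces heat because the cycloaddition has a strongly negative activation volume whereas ethyl ynol ethers fragment to ketene and ethylene above about 100 °C; the pivalate is preferred to an ether at C4 because it lowers the diene LUMO and is inert to 13.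

Step 7
Reactants: 15 5-ethoxy-2,4-bis(4-methoxybenzyl)-3-[2-(3-methoxyphenyl)ethyl]phenyl pivalate
Product: 16 5-ethoxy-2,4-bis(4-methoxybenzyl)-3-[2-(3-methoxyphenyl)ethyl]phenol
Conditions: K2CO3 (cat.), MeOH, THF, 40 °C
Reagents that add atoms: none
Why: Base-catalysed transesterification of an aryl ester; the phenoxide is a good leaving group, so even a pivalate should be methanolysed while the alkyl ethers stay untouched.

Step 8
Reactants: 16 5-ethoxy-2,4-bis(4-methoxybenzyl)-3-[2-(3-methoxyphenyl)ethyl]phenol
Product: 17 shanciguol, 4,6-bis(4-hydroxybenzyl)-5-[2-(3-hydroxyphenyl)ethyl]benzene-1,3-diol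
Conditions: BBr3 (excess), CH2Cl2, −78 °C to rt; then H2O
Reagents that add atoms: none
Why: Lewis-acid dealkylation of aryl alkyl ethers; bromide attacks the O-methyl and O-ethyl carbons of the boron-complexed ethers, and the low temperature should keep the benzyl–arene bonds intact.

## Compound list

1 | 4-(3-methoxyphenyl)butan-2-one | CC(=O)CCc1cccc(OC)c1 | starting material
2 | 4-methoxybenzaldehyde | COc1ccc(C=O)cc1 | starting material
3 | 1-hydroxy-1-(4-methoxyphenyl)-5-(3-methoxyphenyl)pentan-3-one (racemic) | COc1ccc(C(O)CC(=O)CCc2cccc(OC)c2)cc1 | intermediate
4 | (E)-1-(4-methoxyphenyl)-5-(3-methoxyphenyl)pent-1-en-3-one | COc1ccc(/C=C/C(=O)CCc2cccc(OC)c2)cc1 | intermediate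
5 | triethyl{[(2Z)-1-(4-methoxyphenyl)-5-(3-methoxyphenyl)pent-2-en-3-yl]oxy}silane | CC[Si](CC)(CC)O/C(CCc1cccc(OC)c1)=C\Cc1ccc(OC)cc1 | intermediate
6 | malonyl dichloride | O=C(Cl)CC(=O)Cl | starting material
7 | 7-(3-methoxyphenyl)-4-[(4-methoxyphenyl)methyl]-3,5-dioxoheptanoyl chloride (racemic) | O=C(Cl)CC(=O)C(Cc1ccc(OC)cc1)C(=O)CCc1cccc(OC)c1 | intermediate
8 | 4-hydroxy-5-(4-methoxybenzyl)-6-[2-(3-methoxyphenyl)ethyl]-2H-pyran-2-one | O=c1cc(O)c(Cc2ccc(OC)cc2)c(CCc2cccc(OC)c2)o1 | intermediate
9 | 5-(4-methoxybenzyl)-6-[2-(3-methoxyphenyl)ethyl]-2-oxo-2H-pyran-4-yl pivalate | O=c1cc(OC(=O)C(C)(C)C)c(Cc2ccc(OC)cc2)c(CCc2cccc(OC)c2)o1 | intermediate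
10 | ethoxyacetylene | C#COCC | starting material
11 | 4-methoxybenzyl bromide | COc1ccc(CBr)cc1 | starting material
12 | lithium ethoxyacetylide | [Li]C#COCC | intermediate
13 | 1-ethoxy-3-(4-methoxyphenyl)prop-1-yne | CCOC#CCc1ccc(OC)cc1 | intermediate
14 | 8-ethoxy-6,7-bis(4-methoxybenzyl)-1-[2-(3-methoxyphenyl)ethyl]-3-oxo-2-oxabicyclo[2.2.2]octa-5,7-dien-5-yl pivalate (racemic) | O=C1OC2(CCc3cccc(OC)c3)C(Cc3ccc(OC)cc3)=C(OC(=O)C(C)(C)C)C1C(OCC)=C2Cc1ccc(OC)cc1 | intermediate
15 | 5-ethoxy-2,4-bis(4-methoxybenzyl)-3-[2-(3-methoxyphenyl)ethyl]phenyl pivalate | CCOc1cc(OC(=O)C(C)(C)C)c(Cc2ccc(OC)cc2)c(CCc2cccc(OC)c2)c1Cc1ccc(OC)cc1 | intermediate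
16 | 5-ethoxy-2,4-bis(4-methoxybenzyl)-3-[2-(3-methoxyphenyl)ethyl]phenol | CCOc1cc(O)c(Cc2ccc(OC)cc2)c(CCc2cccc(OC)c2)c1Cc1ccc(OC)cc1 | intermediate
17 | shanciguol, 4,6-bis(4-hydroxybenzyl)-5-[2-(3-hydroxyphenyl)ethyl]benzene-1,3-diol | Oc1ccc(Cc2c(O)cc(O)c(Cc3ccc(O)cc3)c2CCc2cccc(O)c2)cc1 | target

## Step count and risks

Total: 8 steps. Longest linear sequence: 7 steps (steps 1, 2, 3, 4, 6, 7, 8); step 5 is the one-step side branch.

**Step 6 (key step).** The cycloaddition may not proceed at a useful rate, because the diene carries three donor substituents and C6 is crowded. The ynol ether may instead be consumed by hydration, by conjugate addition at C4, or by (2+2) addition to the lactone carbonyl. Partial leakage to the other regiochemical sense is also possible. The fallback gives up the cycloaddition and builds the pattern by known electrophilic benzylation of a preformed ring A. It sets out from 11 and returns to the route at 17.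
- Horner–Wadsworth–Emmons olefination of 3-methoxybenzaldehyde with diethyl (3,5-dimethoxybenzyl)phosphonate (NaH, THF) should give (E)-1,3-dimethoxy-5-[2-(3-methoxyphenyl)ethenyl]benzene F1.
- Hydrogenation (H2, Pd/C, EtOAc) gives 1,3-dimethoxy-5-[2-(3-methoxyphenyl)ethyl]benzene F2.
- Twofold Friedel–Crafts benzylation of F2 with 11 (ZnCl2, CH2Cl2, 0 °C) is directed by the methoxy groups to the two positions para to them, which flank the chain, and should give 1,5-dimethoxy-2,4-bis(4-methoxybenzyl)-3-[2-(3-methoxyphenyl)ethyl]benzene F3.
- Demethylation of F3 with BBr3 gives 17.
- The price is regiochemical uncertainty: the position between the two methoxy groups and the monomethoxy ring compete, so a separation would be needed.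

**Step 3.** The HCl released can protodesilylate 5 before acylation, which erases the regiochemical definition of the enol. Self-condensation of malonyl dichloride can lower conversion. The fallback builds the pyrone from a β-keto ester dianion. It sets out from 11 and returns at 8.
- The dianion of methyl acetoacetate (NaH, then n-BuLi, THF, 0 °C) is alkylated at its terminal carbon by 11 to give methyl 5-(4-methoxyphenyl)-3-oxopentanoate F4.
- The dianion of F4 (LiN(iPr)2, THF, −78 °C) is acylated at its γ-carbon by methyl 3-(3-methoxyphenyl)propanoate to give methyl 4-(4-methoxybenzyl)-7-(3-methoxyphenyl)-3,5-dioxoheptanoate F5.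
- Lactonisation of F5 (DBU, PhMe, reflux) with loss of methanol gives 8.

**Step 5.** The basic acetylide can isomerise the product to an alkoxyallene by propargyl-to-allenyl proton shift. Alkylation can be slow compared with decomposition of the bromide. The ynol ether can hydrate during isolation. The fallback forms the same bond by cross-coupling under neutral conditions. It sets out from 10 and returns at 13.
- Lithiation of 10 and quenching with tributyltin chloride gives tributyl(ethoxyethynyl)stannane F6.
- Stille coupling of F6 with 11, catalysed by the zerovalent palladium complex Pd(PPh3)4 in THF at 50 °C, gives 13.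

**Step 8.** The Lewis acid can ionise the electron-rich benzyl–arene bonds, leading to benzyl transfer between rings, and the ethyl ether may be cleaved incompletely. The fallback replaces electrophilic cleavage by nucleophilic cleavage. It sets out from 16 and returns at 17 with no new compound. NaSEt in DMF at 140 °C attacks the O-methyl and O-ethyl carbons by SN2, so no benzylic cation can arise. The work-up must be acidic and oxygen-free to protect the polyphenoxide.

## Further compounds

F1 | step 6 | (E)-1,3-dimethoxy-5-[2-(3-methoxyphenyl)ethenyl]benzene | COc1cccc(/C=C/c2cc(OC)cc(OC)c2)c1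
F2 | step 6 | 1,3-dimethoxy-5-[2-(3-methoxyphenyl)ethyl]benzene | COc1cccc(CCc2cc(OC)cc(OC)c2)c1
F3 | step 6 | 1,5-dimethoxy-2,4-bis(4-methoxybenzyl)-3-[2-(3-methoxyphenyl)ethyl]benzene | COc1ccc(Cc2c(OC)cc(OC)c(Cc3ccc(OC)cc3)c2CCc2cccc(OC)c2)cc1
F4 | step 3 | methyl 5-(4-methoxyphenyl)-3-oxopentanoate | COC(=O)CC(=O)CCc1ccc(OC)cc1
F5 | step 3 | methyl 4-(4-methoxybenzyl)-7-(3-methoxyphenyl)-3,5-dioxoheptanoate (racemic) | COC(=O)CC(=O)C(Cc1ccc(OC)cc1)C(=O)CCc1cccc(OC)c1
F6 | step 5 | tributyl(ethoxyethynyl)stannane | CCCC[Sn](CCCC)(CCCC)C#COCC
F0 | step 8 | none | none
A1 | alternative 1 | 1,7-bis(4-methoxyphenyl)heptane-3,5-dione | COc1ccc(CCC(=O)CC(=O)CCc2ccc(OC)cc2)cc1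
A2 | alternative 1 | (2E)-N-methoxy-3-(3-methoxyphenyl)-N-methylprop-2-enamide | CON(C)C(=O)/C=C/c1cccc(OC)c1
A3 | alternative 1 | (1E)-4-(4-methoxybenzyl)-1-(3-methoxyphenyl)-9-(4-methoxyphenyl)non-1-ene-3,5,7-trione (racemic) | COc1cccc(/C=C/C(=O)C(Cc2ccc(OC)cc2)C(=O)CC(=O)CCc2ccc(OC)cc2)c1
A4 | alternative 1 | 4,6-bis(4-methoxybenzyl)-5-[(E)-2-(3-methoxyphenyl)ethenyl]benzene-1,3-diol | COc1ccc(Cc2c(O)cc(O)c(Cc3ccc(OC)cc3)c2/C=C/c2cccc(OC)c2)cc1
A5 | alternative 2 | 4,6-dimethoxy-2-[2-(3-methoxyphenyl)ethyl]benzene-1,3-dicarbaldehyde | COc1cccc(CCc2c(C=O)c(OC)cc(OC)c2C=O)c1
A6 | alternative 2 | 4-methoxyphenylmagnesium bromide | COc1ccc([Mg]Br)cc1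
A7 | alternative 2 | [4,6-dimethoxy-2-[2-(3-methoxyphenyl)ethyl]-1,3-phenylene]bis[(4-methoxyphenyl)methanol] (mixture of diastereomers) | COc1ccc(C(O)c2c(OC)cc(OC)c(C(O)c3ccc(OC)cc3)c2CCc2cccc(OC)c2)cc1
A8 | alternative 3 | 4-(4-methoxyphenyl)butan-2-one | CC(=O)CCc1ccc(OC)cc1
A9 | alternative 3 | ethyl (2E)-2-(4-methoxybenzyl)-5-(3-methoxyphenyl)pent-2-enoate | CCOC(=O)/C(Cc1ccc(OC)cc1)=C/CCc1cccc(OC)c1
A10 | alternative 3 | 4,6-bis(4-methoxybenzyl)-5-[2-(3-methoxyphenyl)ethyl]cyclohexane-1,3-dione (mixture of diastereomers) | O=C1CC(=O)C(Cc2ccc(OC)cc2)C(CCc2cccc(OC)c2)C1Cc1ccc(OC)cc1
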